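The dihydropyran ring of the chromanol is grown from a five-membered spiro ether instead of being closed directly. The plan exploits the para relationship between O1 (on C8a) and the C6 hydroxyl of the benzene ring and the unsubstituted state of C4a before the step: a 1-oxaspiro[4.5]deca-6,9-dien-8-one, made by oxidative dearomatisation of a para-alkylphenol that already carries the C2 stereocentre from (S)-linalool, undergoes a dienone–phenol 1,2-shift of C4 from C8a to C4a. One operation expands the tetrahydrofuran to the pyran, restores the arene and unveils the C6 phenol. The polyprenyl chain, ending in a carbinol from Sharpless-epoxidised farnesol, is then joined by sulfone alkylation.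

Key step: step 3

Assumption: both stereocentres of the target (chroman C2 and the side-chain carbinol) are S; (S)-(+)-linalool, (2E,6E)-farnesol and (2E,6E,10E)-geranylgeraniol are taken as commercial single isomers, and because the two centres are remote the enantiopurity of each chiral building block sets the diastereomeric purity of the product.

Step 1
Reactants: 1 (S)-(+)-linalool [(3S)-3,7-dimethylocta-1,6-dien-3-ol]; 2 4-bromo-2,3-dimethylphenol
Product: 4 4-[(3S)-3-hydroxy-3,7-dimethyloct-6-en-1-yl]-2,3-dimethylphenol, via B-alkyl-9-BBN borane 3 (not isolated)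
Conditions: 9-BBN dimer, THF, 0 °C to rt; then 2, Pd(OAc)2 (3 mol %), SPhos (6 mol %), K3PO4 (3 M aq., 3.5 equiv), THF, 65 °C
Reagents that add atoms: none
Why: 9-BBN should hydroborate the monosubstituted vinyl group at its terminal carbon and leave the trisubstituted alkene alone, and the primary borane then undergoes B-alkyl Suzuki–Miyaura coupling with the aryl bromide (the phenol carried as its phenoxide), the carbinol stereocentre being untouched.

Step 2
Reactants: 4 4-[(3S)-3-hydroxy-3,7-dimethyloct-6-en-1-yl]-2,3-dimethylphenol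
Product: 5 (2S)-2,6,7-trimethyl-2-(4-methylpent-3-en-1-yl)-1-oxaspiro[4.5]deca-6,9-dien-8-one (both epimers at the spiro carbon C5)
Conditions: PhI(OAc)2 (1.1 equiv), MeCN, 0 °C
Reagents that add atoms: none
Why: Oxidative dearomatisation of the para-alkylphenol gives a phenoxenium-type species that the tethered tertiary hydroxyl should trap at the ipso carbon in a 5-exo closure (oxidative spiroetherification); the spiro centre forms as both epimers, which does not matter because step 3 erases it.

Step 3
Reactants: 5 (2S)-2,6,7-trimethyl-2-(4-methylpent-3-en-1-yl)-1-oxaspiro[4.5]deca-6,9-dien-8-one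
Product: 7 (2S)-2,7,8-trimethyl-2-(4-methylpent-3-en-1-yl)chroman-6-yl pivalate, via chromanol 6 (not isolated)
Conditions: BF3·OEt2 (1.5 equiv), CH2Cl2, −40 to 0 °C; then Et3N (5 equiv), PivCl (1.5 equiv), DMAP (0.1 equiv), 0 °C to rt
Reagents that add atoms: pivaloyl chloride CC(C)(C)C(Cl)=O
Why: BF3 coordination to the C8 carbonyl of the spirodienone makes a hydroxyarenium-type cation with positive charge on the two ring carbons flanking the spiro carbon C5, and the ring methylene C4 then undergoes a 1,2-shift from C5 to the unsubstituted carbon C10, after which loss of the C10 proton rearomatises the ring and the carbonyl becomes the C6 phenol. This is a dienone–phenol (quinol ether) rearrangement, the closest known case being the acid-induced conversion of spiro-ether cyclohexadienones into hydroxylated benzo-fused oxygen heterocycles. The six-membered pyran ring is not closed by a new bond from an open chain: it arises by ring expansion of the five-membered tetrahydrofuran, the arene carbon C10 (the future C4a) being inserted between C4 and the old spiro carbon (the future C8a). No new stereocentre is formed: C2 keeps all four of its bonds and so its (S) configuration from linalool, and the spiro centre is destroyed, so both epimers of 5 converge. The step needs carbon rather than ether-oxygen migration and migration to C10 rather than to the methyl-bearing C6; the first is secured by the ether oxygen, which stabilises the cation left at C5 only when carbon migrates, the second because only the shift to the hydrogen-bearing carbon can end in proton loss, a shift towards C6 being reversible. Quenching BF3 with Et3N and acylating in the same flask caps the air-sensitive chromanol as its pivalate.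

Step 4
Reactants: 7 (2S)-2,7,8-trimethyl-2-(4-methylpent-3-en-1-yl)chroman-6-yl pivalate
Product: 8 (2S)-2-[(3E)-5-hydroxy-4-methylpent-3-en-1-yl]-2,7,8-trimethylchroman-6-yl pivalate
Conditions: SeO2 (0.5 equiv), t-BuOOH (3 equiv), salicylic acid (0.1 equiv), CH2Cl2, rt
Reagents that add atoms: tert-butyl hydroperoxide CC(C)(C)OO (terminal oxygen source, transferred through selenium dioxide O=[Se]=O)
Why: SeO2-mediated allylic oxidation (ene reaction then [2,3]-sigmatropic shift) should hydroxylate the (E)-methyl of the terminal trisubstituted alkene and give the (E)-allylic alcohol, the pivalate keeping the electron-rich chromanol from being oxidised.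

Step 5
Reactants: 8 (2S)-2-[(3E)-5-hydroxy-4-methylpent-3-en-1-yl]-2,7,8-trimethylchroman-6-yl pivalate
Product: 9 (2S)-2-[(3E)-5-bromo-4-methylpent-3-en-1-yl]-2,7,8-trimethylchroman-6-yl pivalate
Conditions: CBr4, PPh3, CH2Cl2, 0 °C
Reagents that add atoms: carbon tetrabromide BrC(Br)(Br)Br
Why: Appel bromination should convert the primary allylic alcohol into the bromide by SN2 displacement of the alkoxyphosphonium group without allylic transposition or loss of E geometry.

Step 6
Reactants: 10 (2E,6E)-farnesol
Product: 11 (2S,3S)-2,3-epoxyfarnesol {[(2S,3S)-3-[(3E)-4,8-dimethylnona-3,7-dien-1-yl]-3-methyloxiran-2-yl]methanol}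
Conditions: Ti(OiPr)4 (10 mol %), L-(+)-diethyl tartrate (12 mol %), t-BuOOH (anhydrous, 2 equiv), 4 Å molecular sieves, CH2Cl2, −20 °C
Reagents that add atoms: tert-butyl hydroperoxide CC(C)(C)OO
Why: Sharpless asymmetric epoxidation is directed by the allylic hydroxyl so that only the C2–C3 alkene reacts, and L-(+)-diethyl tartrate should deliver oxygen to the face that gives the (2S,3S)-epoxide, which fixes the future carbinol configuration at C3.

Step 7
Reactants: 11 (2S,3S)-2,3-epoxyfarnesol
Product: 12 (2R,3S,6E)-1-chloro-2,3-epoxy-3,7,11-trimethyldodeca-6,10-diene (same spatial arrangement as 11; the C2 descriptor changes only because chlorine outranks oxygen)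
Conditions: PPh3, CCl4, NaHCO3, reflux
Reagents that add atoms: carbon tetrachloride ClC(Cl)(Cl)Cl
Why: Appel chlorination of the primary epoxy alcohol under buffered conditions proceeds by SN2 at the carbinol carbon and should leave the epoxide and both stereocentres intact.

Step 8
Reactants: 12 (2R,3S,6E)-1-chloro-2,3-epoxy-3,7,11-trimethyldodeca-6,10-diene
Product: 13 (3S,6E)-3,7,11-trimethyldodeca-6,10-dien-1-yn-3-ol
Conditions: n-BuLi (3.2 equiv), THF, −78 to −30 °C; NH4Cl (aq.)
Reagents that add atoms: none
Why: Base-induced double elimination of the 2,3-epoxy chloride (deprotonation alpha to chlorine, epoxide opening to the chlorovinyl alkoxide, then dehydrochlorination) should give the terminal propargylic alcohol, and because the C3–O bond is never broken the (S) tertiary carbinol is carried over intact.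

Step 9
Reactants: 14 (2E,6E,10E)-geranylgeraniol
Product: 16 [(2E,6E,10E)-3,7,11,15-tetramethylhexadeca-2,6,10,14-tetraen-1-yl]sulfonylbenzene (geranylgeranyl phenyl sulfone), via geranylgeranyl bromide 15 (not isolated)
Conditions: PBr3 (0.4 equiv), Et2O, −10 °C; then PhSO2Na, DMF, rt
Reagents that add atoms: sodium benzenesulfinate [Na+].[O-]S(=O)c1ccccc1
Why: PBr3 converts the primary allylic alcohol into the bromide, which the sulfinate should S-alkylate by SN2 at the primary carbon to give the (E)-allyl sulfone.

Step 10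
Reactants: 16 geranylgeranyl phenyl sulfone
Product: 17 (2E,6E,10E,14E)-2,6,10,14-tetramethyl-16-(phenylsulfonyl)hexadeca-2,6,10,14-tetraen-1-ol
Conditions: SeO2 (0.5 equiv), t-BuOOH (3 equiv), salicylic acid (0.1 equiv), CH2Cl2, rt
Reagents that add atoms: tert-butyl hydroperoxide CC(C)(C)OO (terminal oxygen source, transferred through selenium dioxide O=[Se]=O)
Why: SeO2 allylic oxidation should favour the (E)-methyl of the terminal isopropylidene unit, the most electron-rich and least hindered alkene, the alkene next to the electron-withdrawing sulfone being deactivated.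

Step 11
Reactants: 17 (2E,6E,10E,14E)-2,6,10,14-tetramethyl-16-(phenylsulfonyl)hexadeca-2,6,10,14-tetraen-1-ol
Product: 18 [(2E,6E,10E,14E)-16-chloro-3,7,11,15-tetramethylhexadeca-2,6,10,14-tetraen-1-yl]sulfonylbenzene
Conditions: NCS, Me2S, CH2Cl2, −20 to 0 °C
Reagents that add atoms: N-chlorosuccinimide O=C1CCC(=O)N1Cl
Why: Corey–Kim chlorination converts the primary allylic alcohol into the chloride through an alkoxysulfonium salt and should do so without SN2' transposition.

Step 12
Reactants: 13 (3S,6E)-3,7,11-trimethyldodeca-6,10-dien-1-yn-3-ol; 18 [(2E,6E,10E,14E)-16-chloro-3,7,11,15-tetramethylhexadeca-2,6,10,14-tetraen-1-yl]sulfonylbenzene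
Product: 20 (2E,6E,10E,14E,17E,19S,22E)-3,7,11,15,19,23,27-heptamethyl-1-(phenylsulfonyl)octacosa-2,6,10,14,17,22,26-heptaen-19-ol, via alkenylzirconocene 19 (not isolated)
Conditions: Cp2Zr(H)Cl (2.2 equiv), THF, rt; then 18, Pd(PPh3)4 (5 mol %), THF, rt
Reagents that add atoms: none
Why: Syn hydrozirconation of the terminal alkyne (the first equivalent of Cp2Zr(H)Cl being taken up as the zirconium alkoxide) places zirconium on the terminal carbon to give the (E)-alkenylzirconocene, which under zerovalent palladium catalysis should cross-couple (Negishi-type) with the allylic chloride at its less hindered CH2 terminus with retention of both alkene geometries to form the skipped (E,E)-diene.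

Step 13
Reactants: 20 (2E,6E,10E,14E,17E,19S,22E)-3,7,11,15,19,23,27-heptamethyl-1-(phenylsulfonyl)octacosa-2,6,10,14,17,22,26-heptaen-19-ol; 9 (2S)-2-[(3E)-5-bromo-4-methylpent-3-en-1-yl]-2,7,8-trimethylchroman-6-yl pivalate
Product: 21 (2S)-2-[(3E,7E,11E,15E,19E,22E,24S,27E)-24-hydroxy-4,8,12,16,20,24,28,32-octamethyl-6-(phenylsulfonyl)tritriaconta-3,7,11,15,19,22,27,31-octaen-1-yl]-2,7,8-trimethylchroman-6-yl pivalate (both epimers at the sulfone-bearing carbon)
Conditions: n-BuLi (2.05 equiv), THF/DMPU, −78 °C; then 9, −78 to −40 °C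
Reagents that add atoms: none
Why: Double deprotonation gives the alkoxide and the sulfonyl-stabilised allyl anion, whose alpha carbon should alkylate the primary allylic bromide by SN2 (Biellmann-type sulfone coupling) while the hindered aryl pivalate and the tertiary alkoxide stay inert at −78 °C; the new sulfone-bearing centre is removed in step 14.

Step 14
Reactants: 21 the sulfone pivalate from step 13
Product: 22 (2S)-2-[(3E,7E,11E,15E,19E,22E,24S,27E)-24-hydroxy-4,8,12,16,20,24,28,32-octamethyltritriaconta-3,7,11,15,19,22,27,31-octaen-1-yl]-2,7,8-trimethylchroman-6-ol (target)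
Conditions: PdCl2(dppp) (5 mol %), LiBHEt3 (6 equiv), THF, 0 °C to rt; NH4Cl (aq.)
Reagents that add atoms: none
Why: Palladium-catalysed reductive desulfonylation (ionisation of the allylic sulfone to an allylpalladium species, then hydride delivery from LiBHEt3 to the less substituted terminus) should restore the (E)-trisubstituted alkene, while the excess LiBHEt3 reductively cleaves the aryl pivalate to release the phenol.

Compound list
1 | (S)-(+)-linalool, (3S)-3,7-dimethylocta-1,6-dien-3-ol | CC(C)=CCC[C@@](O)(C)C=C | starting material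
2 | 4-bromo-2,3-dimethylphenol | Cc1c(C)c(Br)ccc1O | starting material
3 | 9-[(3R)-3-hydroxy-3,7-dimethyloct-6-en-1-yl]-9-borabicyclo[3.3.1]nonane | CC(C)=CCC[C@@](O)(C)CCB1C2CCCC1CCC2 | intermediate
4 | 4-[(3S)-3-hydroxy-3,7-dimethyloct-6-en-1-yl]-2,3-dimethylphenol | CC(C)=CCC[C@@](O)(C)CCc1ccc(O)c(C)c1C | intermediate
5 | (2S)-2,6,7-trimethyl-2-(4-methylpent-3-en-1-yl)-1-oxaspiro[4.5]deca-6,9-dien-8-one (both C5 epimers) | CC(C)=CCC[C@@]1(C)CCC2(O1)C=CC(=O)C(C)=C2C | intermediate
6 | (2S)-2,7,8-trimethyl-2-(4-methylpent-3-en-1-yl)chroman-6-ol | CC(C)=CCC[C@@]1(C)CCc2cc(O)c(C)c(C)c2O1 | intermediate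
7 | (2S)-2,7,8-trimethyl-2-(4-methylpent-3-en-1-yl)chroman-6-yl pivalate | CC(C)=CCC[C@@]1(C)CCc2cc(OC(=O)C(C)(C)C)c(C)c(C)c2O1 | intermediate
8 | (2S)-2-[(3E)-5-hydroxy-4-methylpent-3-en-1-yl]-2,7,8-trimethylchroman-6-yl pivalate | OC/C(C)=C/CC[C@@]1(C)CCc2cc(OC(=O)C(C)(C)C)c(C)c(C)c2O1 | intermediate
9 | (2S)-2-[(3E)-5-bromo-4-methylpent-3-en-1-yl]-2,7,8-trimethylchroman-6-yl pivalate | BrC/C(C)=C/CC[C@@]1(C)CCc2cc(OC(=O)C(C)(C)C)c(C)c(C)c2O1 | intermediate
10 | (2E,6E)-farnesol | CC(C)=CCC/C(C)=C/CC/C(C)=C/CO | starting material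
11 | (2S,3S)-2,3-epoxyfarnesol | CC(C)=CCC/C(C)=C/CC[C@]1(C)O[C@H]1CO | intermediate
12 | (2R,3S,6E)-1-chloro-2,3-epoxy-3,7,11-trimethyldodeca-6,10-diene | CC(C)=CCC/C(C)=C/CC[C@]1(C)O[C@H]1CCl | intermediate
13 | (3S,6E)-3,7,11-trimethyldodeca-6,10-dien-1-yn-3-ol | CC(C)=CCC/C(C)=C/CC[C@](C)(O)C#C | intermediate
14 | (2E,6E,10E)-geranylgeraniol | CC(C)=CCC/C(C)=C/CC/C(C)=C/CC/C(C)=C/CO | starting material
15 | (2E,6E,10E)-geranylgeranyl bromide | CC(C)=CCC/C(C)=C/CC/C(C)=C/CC/C(C)=C/CBr | intermediate
16 | (2E,6E,10E)-geranylgeranyl phenyl sulfone | CC(C)=CCC/C(C)=C/CC/C(C)=C/CC/C(C)=C/CS(=O)(=O)c1ccccc1 | intermediate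
17 | (2E,6E,10E,14E)-2,6,10,14-tetramethyl-16-(phenylsulfonyl)hexadeca-2,6,10,14-tetraen-1-ol | OC/C(C)=C/CC/C(C)=C/CC/C(C)=C/CC/C(C)=C/CS(=O)(=O)c1ccccc1 | intermediate
18 | [(2E,6E,10E,14E)-16-chloro-3,7,11,15-tetramethylhexadeca-2,6,10,14-tetraen-1-yl]sulfonylbenzene | ClC/C(C)=C/CC/C(C)=C/CC/C(C)=C/CC/C(C)=C/CS(=O)(=O)c1ccccc1 | intermediate
19 | (E)-alkenylzirconocene chloride of 13 with the hydroxyl as its Cp2ZrCl alkoxide (cyclopentadienyl rings drawn sigma-bonded) | CC(C)=CCC/C(C)=C/CC[C@](C)(O[Zr](Cl)(C1C=CC=C1)C1C=CC=C1)/C=C/[Zr](Cl)(C1C=CC=C1)C1C=CC=C1 | intermediate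
20 | (2E,6E,10E,14E,17E,19S,22E)-3,7,11,15,19,23,27-heptamethyl-1-(phenylsulfonyl)octacosa-2,6,10,14,17,22,26-heptaen-19-ol | CC(C)=CCC/C(C)=C/CC[C@](C)(O)/C=C/C/C(C)=C/CC/C(C)=C/CC/C(C)=C/CC/C(C)=C/CS(=O)(=O)c1ccccc1 | intermediate
21 | (2S)-2-[(3E,7E,11E,15E,19E,22E,24S,27E)-24-hydroxy-4,8,12,16,20,24,28,32-octamethyl-6-(phenylsulfonyl)tritriaconta-3,7,11,15,19,22,27,31-octaen-1-yl]-2,7,8-trimethylchroman-6-yl pivalate (both epimers at the sulfone carbon) | CC(C)=CCC/C(C)=C/CC[C@](C)(O)/C=C/C/C(C)=C/CC/C(C)=C/CC/C(C)=C/CC/C(C)=C/C(S(=O)(=O)c1ccccc1)C/C(C)=C/CC[C@@]1(C)CCc2cc(OC(=O)C(C)(C)C)c(C)c(C)c2O1 | intermediate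
22 | (2S)-2-[(3E,7E,11E,15E,19E,22E,24S,27E)-24-hydroxy-4,8,12,16,20,24,28,32-octamethyltritriaconta-3,7,11,15,19,22,27,31-octaen-1-yl]-2,7,8-trimethylchroman-6-ol | CC(C)=CCC/C(C)=C/CC[C@](C)(O)/C=C/C/C(C)=C/CC/C(C)=C/CC/C(C)=C/CC/C(C)=C/CC/C(C)=C/CC[C@@]1(C)CCc2cc(O)c(C)c(C)c2O1 | target

Total step count: 14. Longest linear sequence: 7 steps (steps 1, 2, 3, 4, 5, 13, 14, from linalool).

Steps most likely to fail

Step 3. The cationic 1,2-shift may take another course: the ether oxygen could migrate in place of C4, or the tertiary C2–O bond could ionise with loss of configuration. The fallback closes the pyran ring directly through a quinone hemiketal, in which the C2–O bond is never broken; it gives up the ring expansion and is held only in reserve. It sets out from 1 (through borane 3, made as in step 1). Suzuki–Miyaura coupling with 1-bromo-2,5-dimethoxy-3,4-dimethylbenzene F2 (from NBS bromination of commercial 1,4-dimethoxy-2,3-dimethylbenzene F1) would give the dimethoxyaryl carbinol F3. Oxidative demethylation with (NH4)2Ce(NO3)6 in aqueous MeCN would give the hydroxyalkyl quinone F4. HC(OMe)3 in MeOH with catalytic TsOH would close the cyclic mixed ketal F5 by addition of the tertiary hydroxyl to the neighbouring quinone carbonyl. Reduction with ascorbic acid (or Zn/AcOH) would expel methanol and aromatise the ring to chromanol 6, which comes back to the route by pivaloylation to 7.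

Step 12. The E geometry of the 2-methylallyl unit may erode through syn–anti isomerisation of the allylpalladium intermediate, or coupling may occur at its internal terminus. The fallback avoids any allyl–metal intermediate and sets out from 13 and 18. Copper-catalysed alkynylation (CuI, K2CO3, NaI, DMF, rt) would displace the primary allylic chloride directly and give the skipped enynol F6. Hydroxyl-directed trans reduction of the propargylic alcohol with NaAlH2(OCH2CH2OMe)2 in THF would then give the (E)-allylic alcohol, coming back to the route at 20.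

Step 10. Site selectivity among the four trisubstituted alkenes may be poor and the product may over-oxidise to the enal. The fallback rebuilds the terminus by cleavage and olefination and sets out from 16. Terminal-selective bromohydrin formation (NBS, aqueous THF, 0 °C) would give bromohydrin F7, and K2CO3 in MeOH would close it to the terminal epoxide F8. Cleavage with H5IO6 would give the trisnor aldehyde F9. Wittig olefination with Ph3P=C(CH3)CO2Et would give the (E)-enoate F10, and reduction with i-Bu2AlH at −78 °C would come back to the route at 17.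

Further compounds
F1 | step 3 | 1,4-dimethoxy-2,3-dimethylbenzene | COc1ccc(OC)c(C)c1C
F2 | step 3 | 1-bromo-2,5-dimethoxy-3,4-dimethylbenzene | COc1cc(Br)c(OC)c(C)c1C
F3 | step 3 | (3S)-1-(2,5-dimethoxy-3,4-dimethylphenyl)-3,7-dimethyloct-6-en-3-ol | CC(C)=CCC[C@@](O)(C)CCc1cc(OC)c(C)c(C)c1OC
F4 | step 3 | 2-[(3S)-3-hydroxy-3,7-dimethyloct-6-en-1-yl]-5,6-dimethyl-1,4-benzoquinone | CC(C)=CCC[C@@](O)(C)CCC1=CC(=O)C(C)=C(C)C1=O
F5 | step 3 | (2S)-8a-methoxy-2,7,8-trimethyl-2-(4-methylpent-3-en-1-yl)-2,3,4,8a-tetrahydro-6H-chromen-6-one (both C8a epimers) | CC(C)=CCC[C@@]1(C)CCC2=CC(=O)C(C)=C(C)C2(OC)O1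
F6 | step 12 | (2E,6E,10E,14E,19S,22E)-3,7,11,15,19,23,27-heptamethyl-1-(phenylsulfonyl)octacosa-2,6,10,14,22,26-hexaen-17-yn-19-ol | CC(C)=CCC/C(C)=C/CC[C@](C)(O)C#CC/C(C)=C/CC/C(C)=C/CC/C(C)=C/CC/C(C)=C/CS(=O)(=O)c1ccccc1
F7 | step 10 | (6E,10E,14E)-3-bromo-2,6,10,14-tetramethyl-16-(phenylsulfonyl)hexadeca-6,10,14-trien-2-ol | CC(C)(O)C(Br)CC/C(C)=C/CC/C(C)=C/CC/C(C)=C/CS(=O)(=O)c1ccccc1
F8 | step 10 | 2,2-dimethyl-3-[(3E,7E,11E)-3,7,11-trimethyl-13-(phenylsulfonyl)trideca-3,7,11-trien-1-yl]oxirane | CC1(C)OC1CC/C(C)=C/CC/C(C)=C/CC/C(C)=C/CS(=O)(=O)c1ccccc1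
F9 | step 10 | (4E,8E,12E)-4,8,12-trimethyl-14-(phenylsulfonyl)tetradeca-4,8,12-trienal | O=CCC/C(C)=C/CC/C(C)=C/CC/C(C)=C/CS(=O)(=O)c1ccccc1
F10 | step 10 | ethyl (2E,6E,10E,14E)-2,6,10,14-tetramethyl-16-(phenylsulfonyl)hexadeca-2,6,10,14-tetraenoate | CCOC(=O)/C(C)=C/CC/C(C)=C/CC/C(C)=C/CC/C(C)=C/CS(=O)(=O)c1ccccc1
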